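After 20.0 h the green run holds 63 % of target beside 35 % of side product, while the violet run, with 6.6 mM of free catalyst against 99 mM, holds 8 % beside 22 %.

| setting | violet | green | alpha | theta | zeta | beta |
|---|---|---|---|---|---|---|
| starting material | 1.2 M | 1.2 M | 1.2 M | 1.2 M | 1.2 M | 1.2 M |
| second substrate | 1.2 M | 1.2 M | 1.20 M | 1.20 M | 1.20 M | 1.20 M |
| free catalyst | 6.6 mM | 99 mM | 8.0 mM | 28 mM | 120 mM | 15 mM |
| remark | run made earlier | run made earlier |  |  |  |  |
| time |  |  | 30 h | 30 h | 30 h | 30 h |

- violet (time / h: target / %, side product / %): 2.00: 2, 1; 5.00: 2, 2; 10.0: 8, 6; 15.0: 3, 14; 20.0: 8, 22
- green (time / h: target / %, side product / %): 1.50: 20, 6; 3.00: 31, 5; 6.00: 45, 13; 12.0: 62, 29; 20.0: 63, 35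

(standard deviation of a reading: 2 percentage points)

- percentages count the starting material that a species holds: one side product counts as two

* the flasks put in order of share of target in all that became target or side product, best first, at 30 h (alpha / theta / zeta / beta)
* the share of target in all that became target or side product of the flask you put first, at 30 h
* the share of target in all that became target or side product of the flask you put last, at 30 h

**Balance level.** Reading the runs as catalysed making of target from starting material and loss of target with starting material to side product, and taking both rates as first order in starting material, makes them balance at one target level, taken as proportional to catalyst. For a used-up charge, with share s and that level r, the series 1 = s + s^2/r + 2s^3/(3r^2) holds to its first terms. Green, whose two products add to nearly all of the charge, has a share of 64.3 %, and putting each answer back gives 116 %, 184 %, 136 % and 158 %. The mean of the last two, 147 %, is my estimate of the balance level, the target level at which making would equal loss on this reading (a selectivity factor).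

**The bracket.** Scaled by catalyst, that estimate is 178 % for zeta and 11.9 % for alpha. Green's share put into zeta's loss terms understates the loss, which bounds zeta from above at 71.2 %, and that answer put back overstates it, which bounds zeta from below at 63.9 %.

**The forecast.** It gives zeta > theta > beta > alpha, with zeta at 68 % (62 % to 74 %), lower than 71.2 % and higher than 63.9 %, and alpha at 24 % (19 % to 30 %), on the ground that “Higher catalyst gives higher share.”

**The flasks.** The order comes out zeta > theta > beta > alpha, with zeta at 70.1 %, inside the bracket, and alpha at 25.5 %.

    starting material + free catalyst ⇌ catalyst intermediate A (K = 0.410 /M, k = 6.80 /M/h)
    catalyst intermediate A → free catalyst + target (k = 6.40 /h)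
    second substrate + free catalyst ⇌ catalyst intermediate B (K = 1.10 /M, k = 5.60 /M/h)
    catalyst intermediate B → free catalyst + second product (k = 100 /h)
    starting material + target → side product (k = 0.0800 /M/h)

At 30.0 h zeta keeps 0.0315 % of starting material and holds 70.0 % of target, lower than its estimated balance level. Alpha at that time holds 10.9 % of target, still made 1.18 times as fast as it is used up, and the 11.9 % scaled from green runs low for alpha, whose target after 300 h stands higher than that, at 14.3 %.

The data were generated by integration with constants of no real substance, and the scatter is random.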